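## Retrosynthetic overview

- **Feature:** the saturated ring C4a-C5-C6-C7-C8-C8a carries O5, O6 and O7 on one face and Cl8 on the other. If Cl8 comes from an oxygen by SN2 inversion, C5-C8 bear four all-cis oxygens. That is the O1-O4 pattern of an α-D-allopyranoside (C8a, C8, C7, C6, C5, C4a = sugar C5, C4, C3, C2, C1, C6).
- **Ring order:** the carbocycle is made first and the γ-pyrone second; the arene is bought.
- **Pyrone:** O1-C2 forms by 6-endo-dig closure of the C8a enol onto an ynone. C4-C4a forms by aldol addition of the C4a enolate to a 5-arylpent-2-ynal, followed by oxidation.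
- **Carbocycle:** C4a-C5 forms by a Ti(IV)-promoted, aglycon-retaining Ferrier-type carbocyclisation of a benzyl 6-deoxy-α-D-ribo-hex-5-enopyranoside. O4 is a TBS ether and serves as the handle for Cl8.
- **Precursors:** the enopyranoside comes from D-glucose and benzyl alcohol through C3 epimerisation to benzyl α-D-allopyranoside. The ynal comes from 3-(3-hydroxy-4-methoxyphenyl)propanoic acid.

Key step: step 10

Remark on the chemistry: benzyl α-D-allopyranoside is reached by C3 epimerisation of the α-glucoside, not by glycosidation of D-allose. In an α-D-allopyranoside O1 and O3 are syn-diaxial, so acid-equilibrated glycosidation of allose is expected to favour the unwanted β-anomer. In the gluco series the α-anomer is favoured, and its axial aglycon then directs the C3 reduction.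

## Route

Step 1
Reactants: 1 D-glucose; 2 benzyl alcohol
Product: 3 benzyl α-D-glucopyranoside
Conditions: BnOH (solvent), Amberlite IR-120 (H+), 85 °C; α-anomer crystallised
Reagents that add atoms: none
Why: Fischer glycosidation under equilibrating acid should favour the pyranoside with the axial aglycon (anomeric effect, unopposed in the gluco series), which sets the α configuration at C1, the future C5 of the target.

Step 2
Reactants: 3 benzyl α-D-glucopyranoside
Product: 4 benzyl α-D-ribo-hexopyranosid-3-ulose
Conditions: [(neocuproine)Pd(μ-OAc)]2(OTf)2 (2.5 mol %), 1,4-benzoquinone, MeCN/H2O 10:1, rt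
Reagents that add atoms: none
Why: Pd(II)/neocuproine-catalysed chemoselective alcohol oxidation of unprotected glucopyranosides is known to single out the C3 carbinol, and it should leave O2, O4, the primary OH and the benzyl glycoside untouched.

Step 3
Reactants: 4 benzyl α-D-ribo-hexopyranosid-3-ulose
Product: 5 benzyl α-D-allopyranoside
Conditions: NaBH4, MeOH, 0 °C
Reagents that add atoms: none
Why: In this borohydride reduction the axial α-benzyloxy group at C1 shields the lower face of C3 syn-axially, so hydride should arrive from the β face and push the new hydroxyl axial, giving the allo configuration (future C7).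

Step 4
Reactants: 5 benzyl α-D-allopyranoside
Product: 6 benzyl 4,6-O-[(R)-benzylidene]-α-D-allopyranoside
Conditions: PhCH(OMe)2 (1.1 equiv), CSA (cat.), MeCN, rt
Reagents that add atoms: benzaldehyde dimethyl acetal, COC(OC)c1ccccc1
Why: Acid-catalysed transacetalisation under thermodynamic control favours the trans-fused 1,3-dioxane on O4/O6 with equatorial phenyl (R acetal carbon), so with about one equivalent of reagent the cis-2,3-diol should stay free.

Step 5
Reactants: 6 benzyl 4,6-O-[(R)-benzylidene]-α-D-allopyranoside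
Product: 7 benzyl 2,3-di-O-benzyl-4,6-O-[(R)-benzylidene]-α-D-allopyranoside
Conditions: NaH, BnBr, Bu4NI (cat.), DMF, 0 °C to rt
Reagents that add atoms: benzyl bromide, BrCc1ccccc1
Why: Williamson etherification of the two remaining hydroxyls; acetal and glycoside are base-stable and no stereocentre is touched.

Step 6
Reactants: 7 benzyl 2,3-di-O-benzyl-4,6-O-[(R)-benzylidene]-α-D-allopyranoside
Product: 8 benzyl 2,3-di-O-benzyl-α-D-allopyranoside
Conditions: AcOH/H2O 4:1, 70 °C
Reagents that add atoms: none
Why: Mild acid hydrolysis cleaves the benzylidene acetal much faster than the pyranosidic acetal and does not affect benzyl ethers.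

Step 7
Reactants: 8 benzyl 2,3-di-O-benzyl-α-D-allopyranoside
Product: 9 benzyl 2,3-di-O-benzyl-6-deoxy-6-iodo-α-D-allopyranoside
Conditions: I2, PPh3, imidazole, toluene, 70 °C
Reagents that add atoms: iodine, II
Why: Garegg-Samuelsson iodination (Appel-type) is selective for the primary alkoxyphosphonium, since SN2 at CH2 is far faster than at the flanked secondary C4.

Step 8
Reactants: 9 benzyl 2,3-di-O-benzyl-6-deoxy-6-iodo-α-D-allopyranoside
Product: 10 benzyl 2,3-di-O-benzyl-4-O-(tert-butyldimethylsilyl)-6-deoxy-6-iodo-α-D-allopyranoside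
Conditions: TBSOTf, 2,6-lutidine, CH2Cl2, 0 °C to rt
Reagents that add atoms: tert-butyldimethylsilyl triflate, CC(C)(C)[Si](C)(C)OS(=O)(=O)C(F)(F)F
Why: Silylation with the reactive silyl triflate covers the hindered equatorial O4 and marks it as the only oxygen orthogonal to the benzyl ethers (future C8 handle).

Step 9
Reactants: 10 benzyl 2,3-di-O-benzyl-4-O-(tert-butyldimethylsilyl)-6-deoxy-6-iodo-α-D-allopyranoside
Product: 11 benzyl 2,3-di-O-benzyl-4-O-(tert-butyldimethylsilyl)-6-deoxy-α-D-ribo-hex-5-enopyranoside
Conditions: DBU, THF, reflux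
Reagents that add atoms: none
Why: E2 dehydroiodination (H5/I6) is the standard entry to hex-5-enopyranosides; only the sugar C5 stereocentre, which is not needed, is removed, and silyl and benzyl ethers tolerate the amidine base.

Step 10
Reactants: 11 benzyl 2,3-di-O-benzyl-4-O-(tert-butyldimethylsilyl)-6-deoxy-α-D-ribo-hex-5-enopyranoside
Product: 13 (2S,3S,4S,5S)-3,4,5-tris(benzyloxy)-2-[(tert-butyldimethylsilyl)oxy]cyclohexan-1-one, via ring-opened titanium enolate/oxocarbenium ion pair 12 (not isolated)
Conditions: Ti(OiPr)Cl3 (2 equiv, preformed solution), CH2Cl2, −78 °C, 15-30 min; H2O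
Reagents that add atoms: none
Why: Ti(OiPr)Cl3 coordinates the ring oxygen O5 of 11, which is both acetal and enol-ether oxygen, and breaks the endocyclic C1-O5 bond to give the contact ion pair 12, a titanium enolate (O5-C5=C6) facing a benzyloxy-stabilised oxocarbenium ion at C1. The enolate carbon C6 then adds to C1 in an intramolecular Mukaiyama-aldol-like step that forms the C4a-C5 bond of the target and closes the carbocycle in the 6-(enolendo)-exo-trig mode. The closest known reaction type is the Lewis-acid-promoted Ferrier-type carbocyclisation of 6-deoxyhex-5-enopyranosides that keeps the aglycon, in its titanium(IV) variant, which leaves the ketone unreduced. The only stereocentre made, sugar C1 (C5 of the target), is re-formed with retention because C6 is delivered to the face that O5 has just left before the C1-C2 bond can rotate, so the benzyloxy group stays cis to O2 (O6) while C2, C3 and C4 are untouched. The step needs endocyclic rather than exocyclic C-O cleavage and retention at C1, and the electron-releasing benzyl aglycon in the axial α position, the bulky and weakly basic OTBS group (which does not draw titanium away from O5) and the low temperature should secure both. At −78 °C and short contact time the β-benzyloxy ketone should not lose benzyl alcohol and the silyl ether should survive.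

Step 11
Reactants: 14 3-(3-hydroxy-4-methoxyphenyl)propanoic acid
Product: 15 benzyl 3-[3-(benzyloxy)-4-methoxyphenyl]propanoate
Conditions: BnBr (2.3 equiv), K2CO3, DMF, 50 °C
Reagents that add atoms: benzyl bromide, BrCc1ccccc1
Why: Double O-alkylation (Williamson etherification of the phenoxide and carboxylate alkylation) masks the phenol with the group that is later removed together with the sugar-derived benzyl ethers.

Step 12
Reactants: 15 benzyl 3-[3-(benzyloxy)-4-methoxyphenyl]propanoate
Product: 16 3-[3-(benzyloxy)-4-methoxyphenyl]propanal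
Conditions: DIBAL-H (1.05 equiv), CH2Cl2, −78 °C; Rochelle salt
Reagents that add atoms: none
Why: Partial ester reduction with DIBAL-H stops at the aluminium hemiacetal at −78 °C, which releases the aldehyde only on work-up.

Step 13
Reactants: 16 3-[3-(benzyloxy)-4-methoxyphenyl]propanal
Product: 17 2-(benzyloxy)-4-(but-3-yn-1-yl)-1-methoxybenzene
Conditions: dimethyl (1-diazo-2-oxopropyl)phosphonate, K2CO3, MeOH, rt
Reagents that add atoms: dimethyl (1-diazo-2-oxopropyl)phosphonate, COP(=O)(OC)C(=[N+]=[N-])C(C)=O
Why: Ohira-Bestmann (Seyferth-Gilbert) homologation converts an enolisable aliphatic aldehyde into the terminal alkyne under mild carbonate conditions.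

Step 14
Reactants: 17 2-(benzyloxy)-4-(but-3-yn-1-yl)-1-methoxybenzene
Product: 19 5-[3-(benzyloxy)-4-methoxyphenyl]pent-2-ynal, via lithium acetylide 18 (not isolated)
Conditions: n-BuLi, THF, −78 °C; DMF, −78 to 0 °C; inverse quench into aq. KH2PO4
Reagents that add atoms: N,N-dimethylformamide, CN(C)C=O
Why: Formylation of a lithium acetylide with DMF, where the buffered inverse quench collapses the hemiaminal alkoxide without conjugate addition of the released amine to the ynal.

Step 15
Reactants: 13 (2S,3S,4S,5S)-3,4,5-tris(benzyloxy)-2-[(tert-butyldimethylsilyl)oxy]cyclohexan-1-one; 19 5-[3-(benzyloxy)-4-methoxyphenyl]pent-2-ynal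
Product: 21 (2S,3S,4S,5S)-3,4,5-tris(benzyloxy)-6-{5-[3-(benzyloxy)-4-methoxyphenyl]-1-hydroxypent-2-yn-1-yl}-2-[(tert-butyldimethylsilyl)oxy]cyclohexan-1-one, via dicyclohexylboron enolate 20 (not isolated)
Conditions: c-Hex2BCl, Et3N, Et2O, 0 °C; 19, −78 to −20 °C; MeOH, pH 7 buffer, 30 % H2O2, 0 °C
Reagents that add atoms: none
Why: Boron-mediated aldol addition, in which soft enolisation removes a proton from the only methylene (C4a) rather than from the hindered silyloxy-bearing C8, and the covalent enol borinate 20 is far less prone than a lithium enolate to expel the β-benzyloxy group; the two new stereocentres (C4a and the carbinol C4, expected anti and on the face opposite O5) are both erased in steps 16 and 17.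

Step 16
Reactants: 21 the aldol adduct of step 15
Product: 22 (2S,3S,4S,5S)-3,4,5-tris(benzyloxy)-6-{5-[3-(benzyloxy)-4-methoxyphenyl]pent-2-ynoyl}-2-[(tert-butyldimethylsilyl)oxy]cyclohexan-1-one (largely enolised; drawn as the diketo tautomer)
Conditions: Dess-Martin periodinane (1.2 equiv), NaHCO3, CH2Cl2, 0 °C
Reagents that add atoms: none
Why: Dess-Martin oxidation of the propargylic β-hydroxy ketone under buffered near-neutral conditions should give the acetylenic β-diketone without any base that could trigger loss of the C5 benzyloxy group; C4a becomes configurationally labile, which is harmless.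

Step 17
Reactants: 22 the acetylenic β-diketone of step 16
Product: 23 (5S,6S,7S,8S)-5,6,7-tris(benzyloxy)-2-{2-[3-(benzyloxy)-4-methoxyphenyl]ethyl}-8-[(tert-butyldimethylsilyl)oxy]-5,6,7,8-tetrahydro-4H-chromen-4-one (O5-O8 all cis)
Conditions: Ph3PAuNTf2 (5 mol %), CH2Cl2, rt
Reagents that add atoms: none
Why: Cycloisomerisation of an acetylenic β-diketone to a γ-pyrone (intramolecular oxa-Michael addition, 6-endo-dig), in which the C8a enol oxygen adds to the π-acid-activated β-carbon C2 of the ynone, the site favoured by carbonyl polarisation over 5-exo attack at C3, and proton transfer makes C4a sp2 under neutral conditions.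

Step 18
Reactants: 23 the 8-O-TBS pyrone of step 17
Product: 24 (5S,6S,7R,8S)-5,6,7-tris(benzyloxy)-2-{2-[3-(benzyloxy)-4-methoxyphenyl]ethyl}-8-hydroxy-5,6,7,8-tetrahydro-4H-chromen-4-one (O5-O8 all cis; the C7 descriptor changes by priority only)
Conditions: HF·pyridine, THF/pyridine, 0 °C to rt
Reagents that add atoms: none
Why: Fluoride-mediated desilylation in a non-basic medium frees only O8 and avoids deprotonating the vinylogously acidic H8, which could expel the C7 benzyloxy group.

Step 19
Reactants: 24 the C8 alcohol of step 18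
Product: 25 (5S,6S,7S,8S)-5,6,7-tris(benzyloxy)-2-{2-[3-(benzyloxy)-4-methoxyphenyl]ethyl}-4-oxo-5,6,7,8-tetrahydro-4H-chromen-8-yl chloromethanesulfonate
Conditions: ClCH2SO2Cl, pyridine, CH2Cl2, 0 °C
Reagents that add atoms: chloromethanesulfonyl chloride, ClCS(=O)(=O)Cl
Why: O-Sulfonylation leaves the C8-O bond, and hence the configuration, intact and installs a leaving group clearly better than mesylate, while avoiding triflic anhydride, which would also attack the nucleophilic pyrone carbonyl.

Step 20
Reactants: 25 the C8 chloromethanesulfonate of step 19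
Product: 26 (5S,6S,7S,8R)-5,6,7-tris(benzyloxy)-2-{2-[3-(benzyloxy)-4-methoxyphenyl]ethyl}-8-chloro-5,6,7,8-tetrahydro-4H-chromen-4-one
Conditions: LiCl (2 equiv), DMF, rt
Reagents that add atoms: lithium chloride, [Li+].[Cl-]
Why: SN2 displacement with inversion sets C8, because the carbon is activated by the adjacent electron-poor pyrone carbon C8a (as in 2-halomethyl-4-pyrones), ionisation there is disfavoured, and the rear face is open since O5-O8 all lie on the other face, so chloride should end up trans to O7.

Step 21
Reactants: 26 the protected 8-chloride of step 20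
Product: 27 (5S,6S,7S,8R)-8-chloro-5,6,7-trihydroxy-2-[2-(3-hydroxy-4-methoxyphenyl)ethyl]-5,6,7,8-tetrahydro-4H-chromen-4-one (target)
Conditions: BCl3 (1 M in CH2Cl2, excess), pentamethylbenzene, CH2Cl2, −78 to −40 °C; MeOH quench, aqueous work-up
Reagents that add atoms: none
Why: Lewis-acid debenzylation with a non-basic cation scavenger removes all four benzyl groups without hydrogenolysis of C8-Cl; BCl3 bound to the pyrone carbonyl makes the heterocycle pyrylium-like, which should suppress ionisation at C5 and C8, and at this temperature the aryl methyl ether should persist.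

## Compound list

| No. | Name | SMILES | Role |
|---|---|---|---|
| 1 | D-glucose | OC[C@H]1OC(O)[C@H](O)[C@@H](O)[C@@H]1O | starting material |
| 2 | benzyl alcohol | OCc1ccccc1 | starting material |
| 3 | benzyl α-D-glucopyranoside | OC[C@H]1O[C@H](OCc2ccccc2)[C@H](O)[C@@H](O)[C@@H]1O | intermediate |
| 4 | benzyl α-D-ribo-hexopyranosid-3-ulose | OC[C@H]1O[C@H](OCc2ccccc2)[C@H](O)C(=O)[C@@H]1O | intermediate |
| 5 | benzyl α-D-allopyranoside | OC[C@H]1O[C@H](OCc2ccccc2)[C@H](O)[C@H](O)[C@@H]1O | intermediate |
| 6 | benzyl 4,6-O-[(R)-benzylidene]-α-D-allopyranoside | C1O[C@@H](c2ccccc2)O[C@@H]2[C@@H]1O[C@H](OCc1ccccc1)[C@H](O)[C@@H]2O | intermediate |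
| 7 | benzyl 2,3-di-O-benzyl-4,6-O-[(R)-benzylidene]-α-D-allopyranoside | C1O[C@@H](c2ccccc2)O[C@@H]2[C@@H]1O[C@H](OCc1ccccc1)[C@H](OCc1ccccc1)[C@@H]2OCc1ccccc1 | intermediate |
| 8 | benzyl 2,3-di-O-benzyl-α-D-allopyranoside | OC[C@H]1O[C@H](OCc2ccccc2)[C@H](OCc2ccccc2)[C@H](OCc2ccccc2)[C@@H]1O | intermediate |
| 9 | benzyl 2,3-di-O-benzyl-6-deoxy-6-iodo-α-D-allopyranoside | IC[C@H]1O[C@H](OCc2ccccc2)[C@H](OCc2ccccc2)[C@H](OCc2ccccc2)[C@@H]1O | intermediate |
| 10 | benzyl 2,3-di-O-benzyl-4-O-TBS-6-deoxy-6-iodo-α-D-allopyranoside | IC[C@H]1O[C@H](OCc2ccccc2)[C@H](OCc2ccccc2)[C@H](OCc2ccccc2)[C@@H]1O[Si](C)(C)C(C)(C)C | intermediate |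
| 11 | benzyl 2,3-di-O-benzyl-4-O-TBS-6-deoxy-α-D-ribo-hex-5-enopyranoside | C=C1[C@@H](O[Si](C)(C)C(C)(C)C)[C@@H](OCc2ccccc2)[C@@H](OCc2ccccc2)[C@@H](OCc2ccccc2)O1 | intermediate |
| 12 | ring-opened titanium enolate/oxocarbenium ion pair (formal zwitterion, not isolated) | C=C(O[Ti-](Cl)(Cl)(Cl)OC(C)C)[C@@H](O[Si](C)(C)C(C)(C)C)[C@@H](OCc1ccccc1)[C@@H](OCc1ccccc1)C=[O+]Cc1ccccc1 | intermediate |
| 13 | (2S,3S,4S,5S)-3,4,5-tris(benzyloxy)-2-(TBSO)cyclohexan-1-one (all four oxygens cis) | O=C1[C@@H](O[Si](C)(C)C(C)(C)C)[C@@H](OCc2ccccc2)[C@@H](OCc2ccccc2)[C@@H](OCc2ccccc2)C1 | intermediate |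
| 14 | 3-(3-hydroxy-4-methoxyphenyl)propanoic acid | COc1ccc(CCC(=O)O)cc1O | starting material |
| 15 | benzyl 3-[3-(benzyloxy)-4-methoxyphenyl]propanoate | COc1ccc(CCC(=O)OCc2ccccc2)cc1OCc1ccccc1 | intermediate |
| 16 | 3-[3-(benzyloxy)-4-methoxyphenyl]propanal | COc1ccc(CCC=O)cc1OCc1ccccc1 | intermediate |
| 17 | 2-(benzyloxy)-4-(but-3-yn-1-yl)-1-methoxybenzene | COc1ccc(CCC#C)cc1OCc1ccccc1 | intermediate |
| 18 | lithium acetylide of 17 (not isolated) | COc1ccc(CCC#C[Li])cc1OCc1ccccc1 | intermediate |
| 19 | 5-[3-(benzyloxy)-4-methoxyphenyl]pent-2-ynal | COc1ccc(CCC#CC=O)cc1OCc1ccccc1 | intermediate |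
| 20 | dicyclohexylboron enolate of 13, C8a=C4a (not isolated) | C1CCCCC1B(C1CCCCC1)OC1=C[C@H](OCc2ccccc2)[C@H](OCc2ccccc2)[C@H](OCc2ccccc2)[C@@H]1O[Si](C)(C)C(C)(C)C | intermediate |
| 21 | aldol adduct; C4a and carbinol configuration immaterial | O=C1[C@@H](O[Si](C)(C)C(C)(C)C)[C@@H](OCc2ccccc2)[C@@H](OCc2ccccc2)[C@@H](OCc2ccccc2)C1C(O)C#CCCc1ccc(OC)c(OCc2ccccc2)c1 | intermediate |
| 22 | acetylenic β-diketone (diketo tautomer drawn) | O=C1[C@@H](O[Si](C)(C)C(C)(C)C)[C@@H](OCc2ccccc2)[C@@H](OCc2ccccc2)[C@@H](OCc2ccccc2)C1C(=O)C#CCCc1ccc(OC)c(OCc2ccccc2)c1 | intermediate |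
| 23 | (5S,6S,7S,8S)-5,6,7-tri-OBn-8-OTBS tetrahydrochromone | COc1ccc(CCc2cc(=O)c3c(o2)[C@@H](O[Si](C)(C)C(C)(C)C)[C@@H](OCc2ccccc2)[C@@H](OCc2ccccc2)[C@H]3OCc2ccccc2)cc1OCc1ccccc1 | intermediate |
| 24 | (5S,6S,7R,8S)-5,6,7-tri-OBn-8-hydroxy tetrahydrochromone | COc1ccc(CCc2cc(=O)c3c(o2)[C@@H](O)[C@@H](OCc2ccccc2)[C@@H](OCc2ccccc2)[C@H]3OCc2ccccc2)cc1OCc1ccccc1 | intermediate |
| 25 | (5S,6S,7S,8S)-8-chloromethanesulfonate | COc1ccc(CCc2cc(=O)c3c(o2)[C@@H](OS(=O)(=O)CCl)[C@@H](OCc2ccccc2)[C@@H](OCc2ccccc2)[C@H]3OCc2ccccc2)cc1OCc1ccccc1 | intermediate |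
| 26 | (5S,6S,7S,8R)-5,6,7-tri-OBn-8-chloro tetrahydrochromone | COc1ccc(CCc2cc(=O)c3c(o2)[C@H](Cl)[C@@H](OCc2ccccc2)[C@@H](OCc2ccccc2)[C@H]3OCc2ccccc2)cc1OCc1ccccc1 | intermediate |
| 27 | (5S,6S,7S,8R)-8-chloro-5,6,7-trihydroxy-2-[2-(3-hydroxy-4-methoxyphenyl)ethyl]-5,6,7,8-tetrahydro-4H-chromen-4-one | COc1ccc(CCc2cc(=O)c3c(o2)[C@H](Cl)[C@@H](O)[C@@H](O)[C@H]3O)cc1O | target |

## Step count

- Total step count: 21.
- Longest linear sequence: 17 (steps 1-10 and 15-21).

## Steps most likely to fail

**Step 10.**
- What may go wrong: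
  - Stereochemical memory may be lost if the ion pair lives long enough for rotation about C1-C2. Retention gets no thermodynamic help here, because the retained benzyloxy group ends up 1,3-syn to the C7 benzyloxy group.
  - Titanium may also induce β-elimination of benzyl alcohol or desilylation.
- Fallback:
  - It sets out from 11. Triisobutylaluminium in toluene (rt to 40 °C) effects the same endocyclic cleavage and reclosure within an aluminium-bound array and reduces the ketone as it forms. This removes the β-elimination pathway.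
  - It should give 3,4,5-tris(benzyloxy)-2-[(tert-butyldimethylsilyl)oxy]cyclohexan-1-ol F1 (O2-O5 all cis as in 13, carbinol configuration immaterial).
  - Dess-Martin oxidation of this alcohol comes back to the route at 13.

**Step 15.**
- What may go wrong:
  - The C5 benzyloxy group may be expelled from the enolate in an E1cB manner.
  - Enolisation may occur towards C8, with epimerisation.
  - The hindered enolate may add only sluggishly.
- Fallback:
  - It sets out from 13. The ketone is added to premixed LDA/TMSCl in THF at −78 °C (internal quench), so the lithium enolate is silylated as it forms. This should give the kinetic trimethylsilyl enol ether F2.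
  - The neutral nucleophile is then combined with ynal 19 under BF3·OEt2 in CH2Cl2 at −78 °C (Mukaiyama aldol addition), with no anionic push towards elimination.
  - The sequence comes back to the route at 21.

**Step 20.**
- What may go wrong:
  - E2 loss of the sulfonate with the antiperiplanar H7 may start a cascade towards aromatisation.
  - The C8 configuration may erode through repeated chloride-for-chloride exchange at this activated position.
- Fallback:
  - It sets out from 24 and bypasses 25. An Appel reaction (PPh3, CCl4, CH2Cl2, 0 °C to rt) activates O8 as the alkoxytriphenylphosphonium chloride F3 (not isolated).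
  - This collapses with inversion inside its own ion pair, without excess free chloride and without a polar aprotic solvent.
  - It comes back to the route at 26.

## Further compounds

F1 | step 10 | 3,4,5-tris(benzyloxy)-2-[(tert-butyldimethylsilyl)oxy]cyclohexan-1-ol (O2-O5 all cis, carbinol unspecified) | OC1[C@@H](O[Si](C)(C)C(C)(C)C)[C@@H](OCc2ccccc2)[C@@H](OCc2ccccc2)[C@@H](OCc2ccccc2)C1
F2 | step 15 | trimethylsilyl enol ether of 13 (C8a=C4a) | C[Si](C)(C)OC1=C[C@H](OCc2ccccc2)[C@H](OCc2ccccc2)[C@H](OCc2ccccc2)[C@@H]1O[Si](C)(C)C(C)(C)C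
F3 | step 20 | alkoxytriphenylphosphonium chloride of 24 | COc1ccc(CCc2cc(=O)c3c(o2)[C@@H](O[P+](c2ccccc2)(c2ccccc2)c2ccccc2)[C@@H](OCc2ccccc2)[C@@H](OCc2ccccc2)[C@H]3OCc2ccccc2)cc1OCc1ccccc1.[Cl-]
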